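## Retrosynthetic overview

1. Target 27 ⇐ Pinnick oxidation of enal 26 ⇐ acid removal of two TBS groups and a dimethyl acetal from 25 ⇐ site-selective esterification of diol 20 at the C3 hydroxyl with acid 23.
2. C6 side chain (hydroxymethylvinyl) ⇐ α-keto ester of 15 by Wittig methylenation and DIBAL-H reduction.
3. Cyclohexane (the only ring, formed in step 9) ⇐ proline-mediated aldol/aldol [4+2] annulation of keto aldehyde 10 with enal 13: C3–C4 by dienamine α-aldol, then C5–C6 by keto ester aldol.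
4. Quaternary C1 of 10 (first stereocentre) ⇐ guanidinium-catalysed enantioselective Claisen rearrangement of 2-alkoxyacrylate 8 ⇐ allylic alcohol 4 + diazophosphonate 6 + CH2O.
5. Ring locants used in all names: C1 = C(CH3)(CH=CH2), C2 = CH2, C3 = CH–O (ester carbon of the target), C4 = CH bearing the propenyl acid unit, C5 = CHOH, C6 = CH bearing the hydroxymethylvinyl unit.

Assumption: the guanidinium catalyst enantiomer in step 6 is the one that gives (4R)-9; the sense of induction is taken by analogy, and the antipode is equally accessible from trans-1,2-diaminocyclohexane.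

## Route

Step 1
Reactants: 1 4,4-dimethoxybutan-2-one; 2 triethyl phosphonoacetate
Product: 3 ethyl (2E)-5,5-dimethoxy-3-methylpent-2-enoate
Conditions: NaH, THF, 0 °C → rt; E isomer separated by chromatography
Reagents that add atoms: none
Why: Horner–Wadsworth–Emmons olefination of the methyl ketone gives the trisubstituted enoate as an E-major mixture, and only one pure geometric isomer is needed because no stereocentre exists yet.

Step 2
Reactants: 3 ethyl (2E)-5,5-dimethoxy-3-methylpent-2-enoate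
Product: 4 (2E)-5,5-dimethoxy-3-methylpent-2-en-1-ol
Conditions: DIBAL-H (i-Bu2AlH), CH2Cl2, −78 → 0 °C; Rochelle salt work-up
Reagents that add atoms: none
Why: DIBAL-H 1,2-reduction of an enoate gives the allylic alcohol and leaves the acetal and the alkene geometry untouched.

Step 3
Reactants: 5 trimethyl phosphonoacetate
Product: 6 methyl 2-diazo-2-(dimethoxyphosphoryl)acetate
Conditions: p-ABSA, DBU, MeCN, 0 °C → rt
Reagents that add atoms: 4-acetamidobenzenesulfonyl azide (p-ABSA), CC(=O)Nc1ccc(cc1)S(=O)(=O)N=[N+]=[N-]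
Why: Regitz diazo transfer to the doubly activated methylene is a standard, high-yielding reaction.

Step 4
Reactants: 4 (2E)-5,5-dimethoxy-3-methylpent-2-en-1-ol; 6 methyl 2-diazo-2-(dimethoxyphosphoryl)acetate
Product: 7 methyl 2-(dimethoxyphosphoryl)-2-{[(2E)-5,5-dimethoxy-3-methylpent-2-en-1-yl]oxy}acetate (racemic at the phosphonate carbon)
Conditions: Rh2(OAc)4 (1 mol%), CH2Cl2, 40 °C, slow addition of 6
Reagents that add atoms: none
Why: Rhodium carbenoid O–H insertion into a primary allylic alcohol is much faster than cyclopropanation of the trisubstituted alkene and gives the α-alkoxy phosphonoacetate.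

Step 5
Reactants: 7 methyl 2-(dimethoxyphosphoryl)-2-{[(2E)-5,5-dimethoxy-3-methylpent-2-en-1-yl]oxy}acetate
Product: 8 methyl 2-{[(2E)-5,5-dimethoxy-3-methylpent-2-en-1-yl]oxy}prop-2-enoate
Conditions: 37% aq. CH2O, K2CO3, THF, rt
Reagents that add atoms: formaldehyde, C=O
Why: Horner–Wadsworth–Emmons methylenation with formaldehyde gives the 2-alkoxyacrylate (an ester-substituted allyl vinyl ether) under conditions too mild for a background Claisen rearrangement.

Step 6
Reactants: 8 methyl 2-{[(2E)-5,5-dimethoxy-3-methylpent-2-en-1-yl]oxy}prop-2-enoate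
Product: 9 methyl (4R)-4-(2,2-dimethoxyethyl)-4-methyl-2-oxohex-5-enoate
Conditions: C2-symmetric guanidinium BArF catalyst of the Jacobsen type (two trans-2-(2-arylpyrrol-1-yl)cyclohexyl arms, 20 mol%), hexanes, 30 °C, 6 d
Reagents that add atoms: none
Why: Gosteli-type [3,3] Claisen rearrangement under hydrogen-bond-donor catalysis, in which the guanidinium binds the ether and ester oxygens and selects one of the two enantiomeric chair transition states, so the (E)-trisubstituted allyl terminus becomes the (R)-quaternary carbon bearing methyl and vinyl.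

Step 7
Reactants: 9 methyl (4R)-4-(2,2-dimethoxyethyl)-4-methyl-2-oxohex-5-enoate
Product: 10 methyl (4R)-4-methyl-2-oxo-4-(2-oxoethyl)hex-5-enoate
Conditions: 1 M aq. HCl, THF, 0 °C → rt
Reagents that add atoms: water, O
Why: Acid hydrolysis of the dimethyl acetal frees the aldehyde, and the quaternary stereocentre cannot epimerise.

Step 8
Reactants: 11 1,1-dimethoxypropan-2-one; 12 (triphenylphosphoranylidene)acetaldehyde
Product: 13 (2E)-4,4-dimethoxy-3-methylbut-2-enal
Conditions: toluene, 90 °C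
Reagents that add atoms: none
Why: Wittig olefination of the activated α,α-dialkoxy ketone with the stabilised formyl ylide gives the β-methyl enal, whose geometry is irrelevant because it is erased in the dienamine of step 9.

Step 9
Reactants: 10 methyl (4R)-4-methyl-2-oxo-4-(2-oxoethyl)hex-5-enoate; 13 (2E)-4,4-dimethoxy-3-methylbut-2-enal
Product: 15 methyl 2-oxo-2-[(1S,3S,4R,5S,6S)-4-(3,3-dimethoxyprop-1-en-2-yl)-1-ethenyl-3,5-dihydroxy-1-methylcyclohex-6-yl]acetate (all ring substituents equatorial except the axial C1 methyl), via open-chain aldol 14 (not isolated)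
Conditions: (S)-proline (30 mol%), DMF, 4 °C, 13 (2.5 equiv) added over 24 h; then Et3N (0.5 equiv), 0 °C → rt
Reagents that add atoms: none
Why: Proposed new method: (S)-proline converts enal 13 into its dienamine by γ-deprotonation of the methyl group, and the dienamine α-carbon adds to the Re face of the unhindered aldehyde of 10 through the carboxylic-acid-bound Houk–List transition state, which sets the (S)-carbinol at C3 and leaves a β,γ-unsaturated aldehyde carrying the 1-(dimethoxymethyl)vinyl group (14); Et3N then enolises the α-keto ester, whose α-carbon closes the ring onto that aldehyde (6-enolexo aldol), and C4, C5 and C6 equilibrate by enolisation and retro-aldol to the all-equatorial chair fixed by the C3 carbinol and the 1,3-cis vinyl group at C1; the closest known reactions are the proline-catalysed aldehyde cross-aldol, dienamine α-functionalisation of β-methyl enals and the nitromethane–dialdehyde double Henry cyclisation.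

Step 10
Reactants: 15 methyl 2-oxo-2-[(1S,3S,4R,5S,6S)-4-(3,3-dimethoxyprop-1-en-2-yl)-1-ethenyl-3,5-dihydroxy-1-methylcyclohex-6-yl]acetate
Product: 17 methyl 2-[(1S,3S,4R,5R,6R)-4-(3,3-dimethoxyprop-1-en-2-yl)-1-ethenyl-1-methyl-3,5-bis(trimethylsilyloxy)cyclohex-6-yl]prop-2-enoate, via bis-TMS keto ester 16 (not isolated)
Conditions: TMSCl, imidazole, CH2Cl2, 0 °C; then Ph3P=CH2 (from Ph3PCH3Br, KN(SiMe3)2), THF, −78 → 0 °C
Reagents that add atoms: chlorotrimethylsilane, C[Si](C)(C)Cl; methylenetriphenylphosphorane, C=P(c1ccccc1)(c1ccccc1)c1ccccc1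
Why: Transient silylation removes the free β-hydroxyl (no retro-aldol or lactonisation), and Wittig methylenation of the highly electrophilic α-keto carbonyl then gives the 2-substituted acrylate faster than the hindered tertiary C6–H is removed, so no stereocentre changes.

Step 11
Reactants: 17 methyl 2-[(1S,3S,4R,5R,6R)-4-(3,3-dimethoxyprop-1-en-2-yl)-1-ethenyl-1-methyl-3,5-bis(trimethylsilyloxy)cyclohex-6-yl]prop-2-enoate
Product: 18 2-[(1S,3S,4R,5R,6R)-4-(3,3-dimethoxyprop-1-en-2-yl)-1-ethenyl-1-methyl-3,5-bis(trimethylsilyloxy)cyclohex-6-yl]prop-2-en-1-ol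
Conditions: DIBAL-H, CH2Cl2, −78 °C; Rochelle salt work-up
Reagents that add atoms: none
Why: DIBAL-H 1,2-reduction of the acrylate gives the allylic alcohol, and the acetal, silyl ethers and alkenes are inert.

Step 12
Reactants: 18 2-[(1S,3S,4R,5R,6R)-4-(3,3-dimethoxyprop-1-en-2-yl)-1-ethenyl-1-methyl-3,5-bis(trimethylsilyloxy)cyclohex-6-yl]prop-2-en-1-ol
Product: 20 (1S,3S,4R,5R,6R)-6-[3-(tert-butyldimethylsilyloxy)prop-1-en-2-yl]-4-(3,3-dimethoxyprop-1-en-2-yl)-1-ethenyl-1-methylcyclohexane-3,5-diol, via TBS bis-TMS ether 19 (not isolated)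
Conditions: TBSCl, imidazole, CH2Cl2, 0 °C; then K2CO3, MeOH, 0 °C
Reagents that add atoms: tert-butyldimethylsilyl chloride (TBSCl), CC(C)(C)[Si](C)(C)Cl
Why: The only free hydroxyl of 18 is silylated, and mild methanolysis then removes the two labile secondary TMS ethers while the primary TBS ether stays.

Step 13
Reactants: 21 ethyl 2-(hydroxymethyl)prop-2-enoate
Product: 22 ethyl 2-{[(tert-butyldimethylsilyl)oxy]methyl}prop-2-enoate
Conditions: TBSCl, imidazole, DMF, rt
Reagents that add atoms: tert-butyldimethylsilyl chloride (TBSCl), CC(C)(C)[Si](C)(C)Cl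
Why: Standard silylation of a primary allylic alcohol.

Step 14
Reactants: 22 ethyl 2-{[(tert-butyldimethylsilyl)oxy]methyl}prop-2-enoate
Product: 23 2-{[(tert-butyldimethylsilyl)oxy]methyl}prop-2-enoic acid
Conditions: LiOH, THF/H2O, 0 °C → rt; then 1 M HCl to pH 3
Reagents that add atoms: lithium hydroxide, [Li+].[OH-]
Why: Saponification of the ethyl ester, with the primary TBS ether stable to cold aqueous LiOH.

Step 15
Reactants: 20 (1S,3S,4R,5R,6R)-6-[3-(tert-butyldimethylsilyloxy)prop-1-en-2-yl]-4-(3,3-dimethoxyprop-1-en-2-yl)-1-ethenyl-1-methylcyclohexane-3,5-diol; 23 2-{[(tert-butyldimethylsilyl)oxy]methyl}prop-2-enoic acid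
Product: 25 (1S,3S,4S,5R,6R)-6-[3-(tert-butyldimethylsilyloxy)prop-1-en-2-yl]-4-(3,3-dimethoxyprop-1-en-2-yl)-1-ethenyl-5-hydroxy-1-methylcyclohex-3-yl 2-{[(tert-butyldimethylsilyl)oxy]methyl}prop-2-enoate, via mixed anhydride 24 (not isolated)
Conditions: 2,4,6-trichlorobenzoyl chloride, Et3N, THF, 0 °C; then 20, DMAP, toluene, 0 °C → rt
Reagents that add atoms: none
Why: Yamaguchi esterification with the bulky mixed anhydride acylates the C3 hydroxyl (flanked by a CH2) in preference to the C5 hydroxyl (flanked by two branched carbons), with retention at C3.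

Step 16
Reactants: 25 (1S,3S,4S,5R,6R)-6-[3-(tert-butyldimethylsilyloxy)prop-1-en-2-yl]-4-(3,3-dimethoxyprop-1-en-2-yl)-1-ethenyl-5-hydroxy-1-methylcyclohex-3-yl 2-{[(tert-butyldimethylsilyl)oxy]methyl}prop-2-enoate
Product: 26 (1S,3S,4S,5R,6R)-1-ethenyl-5-hydroxy-6-(3-hydroxyprop-1-en-2-yl)-1-methyl-4-(3-oxoprop-1-en-2-yl)cyclohex-3-yl 2-(hydroxymethyl)prop-2-enoate (in equilibrium with its C5–O lactol)
Conditions: 1 M aq. HCl, THF, rt
Reagents that add atoms: water, O
Why: Dilute aqueous acid cleaves both primary TBS ethers and hydrolyses the dimethyl acetal to the α-methylene aldehyde while the acrylate ester survives.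

Step 17
Reactants: 26 (1S,3S,4S,5R,6R)-1-ethenyl-5-hydroxy-6-(3-hydroxyprop-1-en-2-yl)-1-methyl-4-(3-oxoprop-1-en-2-yl)cyclohex-3-yl 2-(hydroxymethyl)prop-2-enoate
Product: 27 2-[(1S,2R,3R,4S,6S)-4-ethenyl-2-hydroxy-6-{[2-(hydroxymethyl)prop-2-enoyl]oxy}-3-(3-hydroxyprop-1-en-2-yl)-4-methylcyclohexyl]prop-2-enoic acid (CNP0509685.1)
Conditions: NaClO2, NaH2PO4, 2-methylbut-2-ene, t-BuOH/H2O, 0 °C
Reagents that add atoms: sodium chlorite, [Na+].[O-]Cl=O
Why: Pinnick oxidation converts the α-substituted acrolein (open form of the lactol) into the acrylic acid at pH about 4 without touching the free alcohols, the alkenes or the ester, and the buffered medium avoids lactonisation.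

## Compound list

1 | 4,4-dimethoxybutan-2-one | CC(=O)CC(OC)OC | starting material
2 | triethyl phosphonoacetate | CCOC(=O)CP(=O)(OCC)OCC | starting material
3 | ethyl (2E)-5,5-dimethoxy-3-methylpent-2-enoate | CCOC(=O)/C=C(\C)CC(OC)OC | intermediate
4 | (2E)-5,5-dimethoxy-3-methylpent-2-en-1-ol | OC/C=C(\C)CC(OC)OC | intermediate
5 | trimethyl phosphonoacetate | COC(=O)CP(=O)(OC)OC | starting material
6 | methyl 2-diazo-2-(dimethoxyphosphoryl)acetate | COC(=O)C(=[N+]=[N-])P(=O)(OC)OC | intermediate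
7 | methyl 2-(dimethoxyphosphoryl)-2-{[(2E)-5,5-dimethoxy-3-methylpent-2-en-1-yl]oxy}acetate | COC(=O)C(OC/C=C(\C)CC(OC)OC)P(=O)(OC)OC | intermediate
8 | methyl 2-{[(2E)-5,5-dimethoxy-3-methylpent-2-en-1-yl]oxy}prop-2-enoate | C=C(OC/C=C(\C)CC(OC)OC)C(=O)OC | intermediate
9 | methyl (4R)-4-(2,2-dimethoxyethyl)-4-methyl-2-oxohex-5-enoate | C=C[C@](CC(=O)C(=O)OC)(C)CC(OC)OC | intermediate
10 | methyl (4R)-4-methyl-2-oxo-4-(2-oxoethyl)hex-5-enoate | C=C[C@](CC(=O)C(=O)OC)(C)CC=O | intermediate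
11 | 1,1-dimethoxypropan-2-one | CC(=O)C(OC)OC | starting material
12 | (triphenylphosphoranylidene)acetaldehyde | O=CC=P(c1ccccc1)(c1ccccc1)c1ccccc1 | starting material
13 | (2E)-4,4-dimethoxy-3-methylbut-2-enal | O=C/C=C(\C)C(OC)OC | intermediate
14 | methyl (4R,6S)-4-ethenyl-7-formyl-6-hydroxy-9,9-dimethoxy-4-methyl-8-methylidene-2-oxononanoate (C7 epimers, not isolated) | C=C[C@](CC(=O)C(=O)OC)(C)C[C@H](O)C(C=O)C(=C)C(OC)OC | intermediate
15 | methyl 2-oxo-2-[(1S,3S,4R,5S,6S)-4-(3,3-dimethoxyprop-1-en-2-yl)-1-ethenyl-3,5-dihydroxy-1-methylcyclohex-6-yl]acetate | C=C[C@]1(C)C[C@H](O)[C@@H](C(=C)C(OC)OC)[C@H](O)[C@H]1C(=O)C(=O)OC | intermediate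
16 | methyl 2-oxo-2-[(1S,3S,4R,5S,6S)-4-(3,3-dimethoxyprop-1-en-2-yl)-1-ethenyl-1-methyl-3,5-bis(trimethylsilyloxy)cyclohex-6-yl]acetate (not isolated) | C=C[C@]1(C)C[C@H](O[Si](C)(C)C)[C@@H](C(=C)C(OC)OC)[C@H](O[Si](C)(C)C)[C@H]1C(=O)C(=O)OC | intermediate
17 | methyl 2-[(1S,3S,4R,5R,6R)-4-(3,3-dimethoxyprop-1-en-2-yl)-1-ethenyl-1-methyl-3,5-bis(trimethylsilyloxy)cyclohex-6-yl]prop-2-enoate | C=C[C@]1(C)C[C@H](O[Si](C)(C)C)[C@@H](C(=C)C(OC)OC)[C@H](O[Si](C)(C)C)[C@H]1C(=C)C(=O)OC | intermediate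
18 | 2-[(1S,3S,4R,5R,6R)-4-(3,3-dimethoxyprop-1-en-2-yl)-1-ethenyl-1-methyl-3,5-bis(trimethylsilyloxy)cyclohex-6-yl]prop-2-en-1-ol | C=C[C@]1(C)C[C@H](O[Si](C)(C)C)[C@@H](C(=C)C(OC)OC)[C@H](O[Si](C)(C)C)[C@H]1C(=C)CO | intermediate
19 | tert-butyldimethylsilyl ether of 18 (not isolated) | C=C[C@]1(C)C[C@H](O[Si](C)(C)C)[C@@H](C(=C)C(OC)OC)[C@H](O[Si](C)(C)C)[C@H]1C(=C)CO[Si](C)(C)C(C)(C)C | intermediate
20 | (1S,3S,4R,5R,6R)-6-[3-(tert-butyldimethylsilyloxy)prop-1-en-2-yl]-4-(3,3-dimethoxyprop-1-en-2-yl)-1-ethenyl-1-methylcyclohexane-3,5-diol | C=C[C@]1(C)C[C@H](O)[C@@H](C(=C)C(OC)OC)[C@H](O)[C@H]1C(=C)CO[Si](C)(C)C(C)(C)C | intermediate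
21 | ethyl 2-(hydroxymethyl)prop-2-enoate | C=C(CO)C(=O)OCC | starting material
22 | ethyl 2-{[(tert-butyldimethylsilyl)oxy]methyl}prop-2-enoate | C=C(CO[Si](C)(C)C(C)(C)C)C(=O)OCC | intermediate
23 | 2-{[(tert-butyldimethylsilyl)oxy]methyl}prop-2-enoic acid | C=C(CO[Si](C)(C)C(C)(C)C)C(=O)O | intermediate
24 | 2-{[(tert-butyldimethylsilyl)oxy]methyl}prop-2-enoic 2,4,6-trichlorobenzoic anhydride (not isolated) | C=C(CO[Si](C)(C)C(C)(C)C)C(=O)OC(=O)c1c(Cl)cc(Cl)cc1Cl | intermediate
25 | (1S,3S,4S,5R,6R)-6-[3-(tert-butyldimethylsilyloxy)prop-1-en-2-yl]-4-(3,3-dimethoxyprop-1-en-2-yl)-1-ethenyl-5-hydroxy-1-methylcyclohex-3-yl 2-{[(tert-butyldimethylsilyl)oxy]methyl}prop-2-enoate | C=C[C@]1(C)C[C@H](OC(=O)C(=C)CO[Si](C)(C)C(C)(C)C)[C@@H](C(=C)C(OC)OC)[C@H](O)[C@H]1C(=C)CO[Si](C)(C)C(C)(C)C | intermediate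
26 | (1S,3S,4S,5R,6R)-1-ethenyl-5-hydroxy-6-(3-hydroxyprop-1-en-2-yl)-1-methyl-4-(3-oxoprop-1-en-2-yl)cyclohex-3-yl 2-(hydroxymethyl)prop-2-enoate | C=C[C@]1(C)C[C@H](OC(=O)C(=C)CO)[C@@H](C(=C)C=O)[C@H](O)[C@H]1C(=C)CO | intermediate
27 | 2-[(1S,2R,3R,4S,6S)-4-ethenyl-2-hydroxy-6-{[2-(hydroxymethyl)prop-2-enoyl]oxy}-3-(3-hydroxyprop-1-en-2-yl)-4-methylcyclohexyl]prop-2-enoic acid | C=C[C@]1(C)C[C@H](OC(=O)C(=C)CO)[C@@H](C(=C)C(=O)O)[C@H](O)[C@H]1C(=C)CO | target

## Step count and risks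

Total step count: 17 (13 in the main line, 1 for diazophosphonate 6, 1 for enal 13, 2 for acid 23).
Longest linear sequence: 13 steps (1 → 27 through steps 1, 2, 4, 5, 6, 7, 9, 10, 11, 12, 15, 16, 17).

The three steps most likely to fail:

**Step 9 (the new annulation).** The risks are dienamine attack on the keto ester carbonyl instead of the aldehyde, self-condensation of 13, isomerisation of the β,γ-unsaturated aldehyde 14 before ring closure, and lactonisation of the C5 hydroxyl onto the keto ester. The fallback uses known reactions only, sets out from 10 and returns at 26.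

Keto aldehyde 10 serves as acceptor in an ordinary (S)-proline-catalysed cross-aldol with commercial 4,4-dimethoxybutanal (O=CCCC(OC)OC; DMF, 4 °C, slow addition), which gives the saturated open-chain aldol F1. Et3N closes the ring by the same keto ester aldol to the cyclohexane keto ester diol carrying a 2,2-dimethoxyethyl group at C4 F2. This is taken through the operations of steps 10, 11, 12, 15 and 16, passing the bis-TMS keto ester F3, the bis-TMS acrylate F4, the bis-TMS allylic alcohol F5, the TBS bis-TMS ether F6, the TBS ether diol F7, the C3 ester F8 and, after aqueous HCl, the saturated aldehyde triol F9. The methylene group is then introduced by the amine-catalysed α-methylenation of the aldehyde (37% aq. CH2O, pyrrolidine, propionic acid, i-PrOH, 45 °C), which gives 26.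

**Step 10 (methylenation of a hindered, enolisable α-keto ester).** The risk is enolisation or β-elimination by the basic ylide. The fallback sets out from 15 and returns at 17. After the same silylation, the ketone is treated with Me3SiCH2MgCl/CeCl3 (THF, −78 °C), which adds without enolisation to give the tertiary β-hydroxysilane F10. KH (THF, 0 °C) then effects the Peterson elimination to 17.

**Step 15 (site-selective esterification of a diol).** The risk is acylation at C5 or double acylation. The fallback removes the need for selectivity, sets out from 18 and returns at 26. K2CO3/MeOH gives the free triol F11. TIPDSCl2 (1,3-dichloro-1,1,3,3-tetraisopropyldisiloxane) and imidazole in DMF at 0 °C tie the primary hydroxyl to the neighbouring C5 hydroxyl as the disiloxane-bridged alcohol F12, in which only the C3 hydroxyl is free. Esterification with 23 under the conditions of step 15 gives the bridged ester F13, and 48% aq. HF in MeCN removes all silicon groups and the acetal to give 26.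

## Further compounds

F1 | step 9 | methyl (4R,6S)-4-ethenyl-7-formyl-6-hydroxy-9,9-dimethoxy-4-methyl-2-oxononanoate (C7 epimers) | C=C[C@](CC(=O)C(=O)OC)(C)C[C@H](O)C(C=O)CC(OC)OC
F2 | step 9 | methyl 2-oxo-2-[4-(2,2-dimethoxyethyl)-1-ethenyl-3,5-dihydroxy-1-methylcyclohex-6-yl]acetate (same ring configuration as 15) | C=C[C@]1(C)C[C@H](O)[C@@H](CC(OC)OC)[C@H](O)[C@H]1C(=O)C(=O)OC
F3 | step 9 | 3,5-bis(trimethylsilyl) ether of F2 | C=C[C@]1(C)C[C@H](O[Si](C)(C)C)[C@@H](CC(OC)OC)[C@H](O[Si](C)(C)C)[C@H]1C(=O)C(=O)OC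
F4 | step 9 | methyl 2-[4-(2,2-dimethoxyethyl)-1-ethenyl-1-methyl-3,5-bis(trimethylsilyloxy)cyclohex-6-yl]prop-2-enoate | C=C[C@]1(C)C[C@H](O[Si](C)(C)C)[C@@H](CC(OC)OC)[C@H](O[Si](C)(C)C)[C@H]1C(=C)C(=O)OC
F5 | step 9 | 2-[4-(2,2-dimethoxyethyl)-1-ethenyl-1-methyl-3,5-bis(trimethylsilyloxy)cyclohex-6-yl]prop-2-en-1-ol | C=C[C@]1(C)C[C@H](O[Si](C)(C)C)[C@@H](CC(OC)OC)[C@H](O[Si](C)(C)C)[C@H]1C(=C)CO
F6 | step 9 | tert-butyldimethylsilyl ether of F5 | C=C[C@]1(C)C[C@H](O[Si](C)(C)C)[C@@H](CC(OC)OC)[C@H](O[Si](C)(C)C)[C@H]1C(=C)CO[Si](C)(C)C(C)(C)C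
F7 | step 9 | 6-[3-(tert-butyldimethylsilyloxy)prop-1-en-2-yl]-4-(2,2-dimethoxyethyl)-1-ethenyl-1-methylcyclohexane-3,5-diol | C=C[C@]1(C)C[C@H](O)[C@@H](CC(OC)OC)[C@H](O)[C@H]1C(=C)CO[Si](C)(C)C(C)(C)C
F8 | step 9 | C3 2-{[(tert-butyldimethylsilyl)oxy]methyl}prop-2-enoate of F7 | C=C[C@]1(C)C[C@H](OC(=O)C(=C)CO[Si](C)(C)C(C)(C)C)[C@@H](CC(OC)OC)[C@H](O)[C@H]1C(=C)CO[Si](C)(C)C(C)(C)C
F9 | step 9 | 1-ethenyl-5-hydroxy-6-(3-hydroxyprop-1-en-2-yl)-1-methyl-4-(2-oxoethyl)cyclohex-3-yl 2-(hydroxymethyl)prop-2-enoate | C=C[C@]1(C)C[C@H](OC(=O)C(=C)CO)[C@@H](CC=O)[C@H](O)[C@H]1C(=C)CO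
F10 | step 10 | methyl 2-hydroxy-3-(trimethylsilyl)-2-[4-(3,3-dimethoxyprop-1-en-2-yl)-1-ethenyl-1-methyl-3,5-bis(trimethylsilyloxy)cyclohex-6-yl]propanoate | C=C[C@]1(C)C[C@H](O[Si](C)(C)C)[C@@H](C(=C)C(OC)OC)[C@H](O[Si](C)(C)C)[C@H]1C(O)(C[Si](C)(C)C)C(=O)OC
F11 | step 15 | 4-(3,3-dimethoxyprop-1-en-2-yl)-1-ethenyl-6-(3-hydroxyprop-1-en-2-yl)-1-methylcyclohexane-3,5-diol | C=C[C@]1(C)C[C@H](O)[C@@H](C(=C)C(OC)OC)[C@H](O)[C@H]1C(=C)CO
F12 | step 15 | 1,1,3,3-tetraisopropyldisiloxane-1,3-diyl ether bridging the C5 and side-chain hydroxyls of F11 | C=C[C@]1(C)C[C@H](O)[C@@H](C(=C)C(OC)OC)[C@H](O2)[C@H]1C(=C)CO[Si](C(C)C)(C(C)C)O[Si]2(C(C)C)C(C)C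
F13 | step 15 | C3 2-{[(tert-butyldimethylsilyl)oxy]methyl}prop-2-enoate of F12 | C=C[C@]1(C)C[C@H](OC(=O)C(=C)CO[Si](C)(C)C(C)(C)C)[C@@H](C(=C)C(OC)OC)[C@H](O2)[C@H]1C(=C)CO[Si](C(C)C)(C(C)C)O[Si]2(C(C)C)C(C)C
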